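**Plan**
- Retrosynthesis: open the γ-lactone (C12–O6) to a 6,12-diol and remove the O8 and O3 esters; cut the ten-membered carbocycle at C1–C2 by a retro-Claisen transform, which leads back to the eight-membered lactone O9–C3(=O)–C4(Me)=C5–C6–C7–C8–C9 with C10(Me)=C1H–OSi on C9; then cut C4=C5 (ring-closing metathesis), C6–C7 (zinc allylation), C7=C11 (cross-metathesis) and C8–C9 (alkoxyallylboration).
- Forward: open chain C7–C10/C1 → cis-butyrolactone (C6–C7) → masked as 6,12-diol → eight-membered enoate lactone → ten-membered carbocycle by carbonyl methylenation and [3,3] shift (ring expansion by two atoms) → esters → α-methylene-γ-lactone last.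
- Enabling feature: the β-oxy γ,δ-unsaturated ketone array C3(=O)–C2H2–C1H(O)–C10(Me)=C9 inside the cis,cis-cyclodeca-1,6-diene is the retron of a Claisen shift; C2 is the only unsubstituted ring carbon and can come from a methylene reagent, and C9 can carry the ring oxygen of a lactone two atoms smaller.
- Stereochemistry: C8/C9 from the Ipc2B reagent; C7 and C6 from C8 in the zinc allylation; C1 by chirality transfer from C9 (then lost) across the (E)-silyl enol ether; both Z ring olefins by ring constraint; C3 by CBS reduction; the ester stereocentre from (R)-2-methylbutanoic acid.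

Key step: step 11

Remark: atoms carry germacranolide locants throughout (ring C1–C10, C14 on C10, C15 on C4, lactone carbons C11–C13); 2-methylmalondialdehyde (1) and allyl methoxymethyl ether (3) are taken as catalogue compounds.

Step 1
Reactants: 1 2-methylmalondialdehyde (enol form)
Product: 2 (E)-2-methyl-3-(triisopropylsilyloxy)prop-2-enal
Conditions: TIPSCl, Et3N, CH2Cl2, 0 °C → rt
Reagents that add atoms: triisopropylsilyl chloride, CC(C)[Si](Cl)(C(C)C)C(C)C
Why: O-silylation of the enolised 1,3-dialdehyde (silyl enol ether formation) should give the conjugated (E)-isomer with O trans to CHO, which fixes the enol-ether geometry used in step 11.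

Step 2
Reactants: 3 allyl methoxymethyl ether; 2 (E)-2-methyl-3-(triisopropylsilyloxy)prop-2-enal
Product: 5 (3S,4S,1E)-4-(methoxymethoxy)-2-methyl-1-(triisopropylsilyloxy)hexa-1,5-dien-3-ol, via Z-alkoxyallyl-diisopinocampheylborane 4 (not isolated)
Conditions: 3, s-BuLi, THF, −78 °C; (+)-Ipc2BOMe [from (−)-α-pinene]; BF3·OEt2; then 2, −78 °C; NaBO3·4H2O, THF/H2O, rt
Reagents that add atoms: none
Why: γ-Alkoxyallylboration (Brown type) through a closed chair transition state: the (Z)-alkoxyallyl unit gives the 8,9-syn product and this Ipc antipode should deliver the allyl unit to the Re face of the aldehyde, setting C9 (S) and C8 (S here, R in the target).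

Step 3
Reactants: 5 syn-alkoxy alcohol
Product: 6 9-O-triethylsilyl ether of 5
Conditions: TESOTf, 2,6-lutidine, CH2Cl2, −78 °C
Reagents that add atoms: triethylsilyl triflate, CC[Si](CC)(CC)OS(=O)(=O)C(F)(F)F
Why: Base-buffered silyl ether formation protects O9 and keeps the acid-labile γ-oxy enol ether intact.

Step 4
Reactants: 6 triethylsilyl ether; 7 methyl 2-(bromomethyl)acrylate
Product: 8 methyl (2Z,4S,5S,6E)-2-(bromomethyl)-4-(methoxymethoxy)-6-methyl-5-(triethylsilyloxy)-7-(triisopropylsilyloxy)hepta-2,6-dienoate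
Conditions: Hoveyda–Grubbs II (10 mol %), 7 (5 equiv), CH2Cl2, 40 °C
Reagents that add atoms: none
Why: Olefin cross-metathesis of the only terminal olefin with a 1,1-disubstituted acrylate should give the thermodynamic trisubstituted isomer (C8 cis to CH2Br), the hindered trisubstituted silyl enol ether staying inert.

Step 5
Reactants: 8 allylic bromide; 9 acrolein
Product: 11 cis-fused α-methylene-γ-butyrolactone (C12–O6) with vinyl on C6, via syn-hydroxy ester 10 (not isolated)
Conditions: Zn dust, sat. aq. NH4Cl/THF, 0 °C → rt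
Reagents that add atoms: none
Why: Zinc Barbier (SE2') allylation through a six-membered chair transition state: the (Z)-allylzinc gives the 6,7-syn adduct, which lactonises to the cis lactone, and with H8 held in the olefin plane by A(1,3) strain (O8 can also bind zinc) acrolein should add to C7 anti to the C9 branch, setting C7 and C6 as in the target.

Step 6
Reactants: 11 cis-lactone
Product: 12 6,12-diol (2-methylene-1,4-diol)
Conditions: DIBAL-H (4 equiv), CH2Cl2, −78 → 0 °C; Rochelle salt
Reagents that add atoms: none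
Why: DIBAL-H reduction of the lactone to the diol takes C12 out of the carbonyl level, so that only one ester carbonyl is present at the methylenation stage.

Step 7
Reactants: 12 6,12-diol
Product: 13 6,12-bis(tert-butyldimethylsilyl) ether
Conditions: TBSOTf, 2,6-lutidine, CH2Cl2, −78 → 0 °C
Reagents that add atoms: tert-butyldimethylsilyl triflate, CC(C)(C)[Si](C)(C)OS(=O)(=O)C(F)(F)F
Why: Standard silyl ether formation at the primary and the secondary allylic hydroxyl.

Step 8
Reactants: 13 tris-silyl ether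
Product: 14 C9 alcohol
Conditions: HF·pyridine, pyridine, THF, 0 °C
Reagents that add atoms: none
Why: Selective desilylation: under pyridine-buffered HF a triethylsilyl ether should be cleaved much faster than the tert-butyldimethylsilyl ethers or the hindered triisopropylsilyl enol ether.

Step 9
Reactants: 14 C9 alcohol
Product: 15 C9 methacrylate
Conditions: methacrylic anhydride, Et3N, DMAP (cat.), CH2Cl2, rt
Reagents that add atoms: methacrylic anhydride, CC(=C)C(=O)OC(=O)C(C)=C
Why: DMAP-catalysed O-acylation brings in C3, C4 and C15 and forms the O9–C3 bond of the future eight-membered lactone.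

Step 10
Reactants: 15 methacrylate
Product: 16 eight-membered lactone (3Z)-3-methyl-5-(TBS-oxy)-6-[3-(TBS-oxy)prop-1-en-2-yl]-7-(methoxymethoxy)-8-[(E)-1-(TIPS-oxy)prop-1-en-2-yl]-5,6,7,8-tetrahydro-2H-oxocin-2-one
Conditions: Hoveyda–Grubbs II (15 mol %), toluene (1 mM), 80 °C
Reagents that add atoms: none
Why: Ring-closing metathesis between the C5 vinyl group and the methacrylate should close the eight-membered enoate lactone, in which only the Z (cis) C4=C5 olefin is possible.

Step 11
Reactants: 16 eight-membered lactone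
Product: 18 (4Z,9Z)-cyclodeca-4,9-dienone with C3=O and 1-OTIPS, via 2-methylidene-oxocine 17 (not isolated)
Conditions: Cp2TiMe2 (3 equiv), toluene, 75 °C, dark; then 110 °C
Reagents that add atoms: dimethyltitanocene, C[Ti](C)(C1C=CC=C1)C1C=CC=C1
Why: Cp2Ti=CH2, released from Cp2TiMe2 on heating, methylenates the lactone carbonyl C3 through an oxatitanacyclobutane to give the dienyl enol ether 17, whose allyl vinyl ether unit C2=C3–O9–C9–C10=C1 then undergoes a concerted suprafacial [3,3]-sigmatropic (Claisen) shift in which C2–C1 forms as O9–C9 breaks and C3 becomes the ketone. The closest known reaction type is the lactone methylenation–Claisen ring expansion of 2-methylene oxacycles that carry an alkenyl group next to oxygen, which enlarges the ring by two atoms (here 8 → 10). The ten-membered carbocycle closes through a bridged six-centre transition state in which the five-atom tether C4–C8 links C3 to C9, so that C8 must sit pseudo-axial (cis to C1) and the new C9=C10 olefin is Z. The only new stereocentre, C1, is set by chirality transfer from C9 (S, destroyed in the step) across the (E)-enol ether, C2 adding to the face of C1 from which O9 leaves, which gives 1S. The step needs the [3,3] path over ionisation/[1,3] shift and over a 1,5-hydrogen shift of the dienyl ether, and Z over E; the neutral non-polar medium, the donor silyloxy group on C1 and the nearly strain-free cis,cis-cyclodeca-1,6-diene skeleton of the product should secure this.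

Step 12
Reactants: 18 cyclodecadienone
Product: 19 (3S)-allylic alcohol
Conditions: (R)-Me-CBS, catecholborane, toluene, −78 °C
Reagents that add atoms: none
Why: CBS reduction: the α-methyl-alkenyl arm of the enone acts as the large group and the C2 methylene as the small one, so the (R)-oxazaborolidine should give the 3S alcohol under reagent control.

Step 13
Reactants: 19 (3S)-alcohol
Product: 20 3-acetate
Conditions: Ac2O, pyridine, DMAP (cat.), CH2Cl2, rt
Reagents that add atoms: acetic anhydride, CC(=O)OC(C)=O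
Why: Standard DMAP-catalysed acetylation of the secondary allylic alcohol.

Step 14
Reactants: 20 3-acetate
Product: 21 C8 alcohol
Conditions: Me2BBr, CH2Cl2, −78 °C; then sat. aq. NaHCO3
Reagents that add atoms: none
Why: Methoxymethyl ether cleavage by bromodimethylborane at −78 °C (bromide transfer to the acetal carbon) should leave silyl ethers, the allylic acetate and the olefins untouched.

Step 15
Reactants: 21 C8 alcohol; 22 (R)-2-methylbutanoic acid
Product: 23 8-[(R)-2-methylbutanoate]
Conditions: DCC, DMAP (cat.), CH2Cl2, 0 °C → rt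
Reagents that add atoms: none
Why: Steglich esterification at low temperature installs the chiral-pool acyl group without epimerising its α-stereocentre.

Step 16
Reactants: 23 fully protected diester
Product: 24 1,6,12-triol
Conditions: HF·pyridine, THF, 0 °C → rt
Reagents that add atoms: none
Why: Global desilylation with HF·pyridine is non-basic, so acyl migration is avoided and both esters should stay in place.

Step 17
Reactants: 24 1,6,12-triol
Product: 27 target CNP0282531.1, via enal 25 (not isolated), via lactol 26 (not isolated)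
Conditions: TEMPO (0.2 equiv), PhI(OAc)2 (2.5 equiv), CH2Cl2, rt
Reagents that add atoms: none
Why: TEMPO/PhI(OAc)2 oxidative lactonisation: the oxoammonium oxidant is selective for the primary allylic alcohol, the enal is trapped by the cis C6 hydroxyl as the lactol, and this is oxidised on to the α-methylene-γ-lactone while the secondary C1 alcohol should remain.

**Compound list**
1 | 2-methylmalondialdehyde, enol form [(E)-3-hydroxy-2-methylprop-2-enal] | O=C/C(C)=C/O | starting material
2 | (E)-2-methyl-3-(triisopropylsilyloxy)prop-2-enal (C9, C10, C14, C1) | O=C/C(C)=C/O[Si](C(C)C)(C(C)C)C(C)C | intermediate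
3 | allyl methoxymethyl ether [3-(methoxymethoxy)prop-1-ene] | C=CCOCOC | starting material
4 | [(Z)-3-(methoxymethoxy)prop-2-enyl]bis(isopinocampheyl)borane, Ipc from (−)-α-pinene | C[C@@H]1[C@@H](B(C/C=C\OCOC)[C@H]2C[C@H]3C[C@@H]([C@@H]2C)C3(C)C)C[C@H]2C[C@@H]1C2(C)C | intermediate (not isolated)
5 | (3S,4S,1E)-4-(methoxymethoxy)-2-methyl-1-(triisopropylsilyloxy)hexa-1,5-dien-3-ol (C9–OH, C8–OMOM, 8,9-syn) | C=C[C@H](OCOC)[C@@H](O)/C(C)=C/O[Si](C(C)C)(C(C)C)C(C)C | intermediate
6 | 9-O-triethylsilyl ether of 5 | C=C[C@H](OCOC)[C@@H](O[Si](CC)(CC)CC)/C(C)=C/O[Si](C(C)C)(C(C)C)C(C)C | intermediate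
7 | methyl 2-(bromomethyl)acrylate | C=C(CBr)C(=O)OC | starting material
8 | methyl (2Z,4S,5S,6E)-2-(bromomethyl)-4-(methoxymethoxy)-6-methyl-5-(triethylsilyloxy)-7-(triisopropylsilyloxy)hepta-2,6-dienoate | COC(=O)/C(CBr)=C/[C@H](OCOC)[C@@H](O[Si](CC)(CC)CC)/C(C)=C/O[Si](C(C)C)(C(C)C)C(C)C | intermediate
9 | acrolein | C=CC=O | starting material
10 | open 6,7-syn hydroxy ester: methyl 2-methylidene-4-hydroxyhex-5-enoate carrying on C7 the chain C8(OMOM)–C9(OTES)–C10(Me)=C1H(OTIPS) | COC(=O)C(=C)[C@@H]([C@@H](O)C=C)[C@H](OCOC)[C@@H](O[Si](CC)(CC)CC)/C(C)=C/O[Si](C(C)C)(C(C)C)C(C)C | intermediate (not isolated)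
11 | cis-fused α-methylene-γ-butyrolactone (C12–O6), vinyl on C6, chain C8(OMOM)–C9(OTES)–C10(Me)=C1H(OTIPS) on C7; C6, C7, C8 as in the target, C9 S | C=C1C(=O)O[C@@H](C=C)[C@H]1[C@H](OCOC)[C@@H](O[Si](CC)(CC)CC)/C(C)=C/O[Si](C(C)C)(C(C)C)C(C)C | intermediate
12 | 6,12-diol from reduction of 11 | OCC(=C)[C@@H]([C@@H](O)C=C)[C@H](OCOC)[C@@H](O[Si](CC)(CC)CC)/C(C)=C/O[Si](C(C)C)(C(C)C)C(C)C | intermediate
13 | 6,12-bis(tert-butyldimethylsilyl) ether of 12 | CC(C)(C)[Si](C)(C)OCC(=C)[C@@H]([C@@H](O[Si](C)(C)C(C)(C)C)C=C)[C@H](OCOC)[C@@H](O[Si](CC)(CC)CC)/C(C)=C/O[Si](C(C)C)(C(C)C)C(C)C | intermediate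
14 | C9 alcohol (triethylsilyl group removed) | CC(C)(C)[Si](C)(C)OCC(=C)[C@@H]([C@@H](O[Si](C)(C)C(C)(C)C)C=C)[C@H](OCOC)[C@@H](O)/C(C)=C/O[Si](C(C)C)(C(C)C)C(C)C | intermediate
15 | C9 methacrylate | CC(C)(C)[Si](C)(C)OCC(=C)[C@@H]([C@@H](O[Si](C)(C)C(C)(C)C)C=C)[C@H](OCOC)[C@@H](OC(=O)C(C)=C)/C(C)=C/O[Si](C(C)C)(C(C)C)C(C)C | intermediate
16 | eight-membered lactone O9–C3(=O)–C4(Me)=C5–C6(OTBS)–C7–C8(OMOM)–C9, 4Z, with (E)-C10(Me)=C1H(OTIPS) on C9 | C/C1=C/[C@H](O[Si](C)(C)C(C)(C)C)[C@H](C(=C)CO[Si](C)(C)C(C)(C)C)[C@H](OCOC)[C@H](/C(C)=C/O[Si](C(C)C)(C(C)C)C(C)C)OC1=O | intermediate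
17 | 2-methylidene-oxocine (enol ether of 16, C3=C2H2) | C/C1=C/[C@H](O[Si](C)(C)C(C)(C)C)[C@H](C(=C)CO[Si](C)(C)C(C)(C)C)[C@H](OCOC)[C@H](/C(C)=C/O[Si](C(C)C)(C(C)C)C(C)C)OC1=C | intermediate (not isolated)
18 | ten-membered (4Z,9Z)-dienone: C3 ketone, (1S)-OTIPS, 6-OTBS, 8-OMOM, 7-[3-(TBS-oxy)prop-1-en-2-yl] | C=C(CO[Si](C)(C)C(C)(C)C)[C@H]1[C@@H](O[Si](C)(C)C(C)(C)C)/C=C(/C)C(=O)C[C@H](O[Si](C(C)C)(C(C)C)C(C)C)/C(C)=C\[C@H]1OCOC | intermediate
19 | (3S)-allylic alcohol | C=C(CO[Si](C)(C)C(C)(C)C)[C@H]1[C@@H](O[Si](C)(C)C(C)(C)C)/C=C(/C)[C@@H](O)C[C@H](O[Si](C(C)C)(C(C)C)C(C)C)/C(C)=C\[C@H]1OCOC | intermediate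
20 | 3-acetate | C=C(CO[Si](C)(C)C(C)(C)C)[C@H]1[C@@H](O[Si](C)(C)C(C)(C)C)/C=C(/C)[C@@H](OC(C)=O)C[C@H](O[Si](C(C)C)(C(C)C)C(C)C)/C(C)=C\[C@H]1OCOC | intermediate
21 | C8 alcohol | C=C(CO[Si](C)(C)C(C)(C)C)[C@H]1[C@@H](O[Si](C)(C)C(C)(C)C)/C=C(/C)[C@@H](OC(C)=O)C[C@H](O[Si](C(C)C)(C(C)C)C(C)C)/C(C)=C\[C@H]1O | intermediate
22 | (R)-2-methylbutanoic acid | CC[C@@H](C)C(=O)O | starting material
23 | 8-[(R)-2-methylbutanoate] | C=C(CO[Si](C)(C)C(C)(C)C)[C@H]1[C@@H](O[Si](C)(C)C(C)(C)C)/C=C(/C)[C@@H](OC(C)=O)C[C@H](O[Si](C(C)C)(C(C)C)C(C)C)/C(C)=C\[C@H]1OC(=O)[C@H](C)CC | intermediate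
24 | 1,6,12-triol | C=C(CO)[C@H]1[C@@H](O)/C=C(/C)[C@@H](OC(C)=O)C[C@H](O)/C(C)=C\[C@H]1OC(=O)[C@H](C)CC | intermediate
25 | C12 enal | C=C(C=O)[C@H]1[C@@H](O)/C=C(/C)[C@@H](OC(C)=O)C[C@H](O)/C(C)=C\[C@H]1OC(=O)[C@H](C)CC | intermediate (not isolated)
26 | 6,12-lactol (both anomers) | C=C1C(O)O[C@H]2/C=C(/C)[C@@H](OC(C)=O)C[C@H](O)/C(C)=C\[C@@H](OC(=O)[C@H](C)CC)[C@@H]12 | intermediate (not isolated)
27 | CNP0282531.1 | C=C1C(=O)O[C@H]2/C=C(/C)[C@@H](OC(C)=O)C[C@H](O)/C(C)=C\[C@@H](OC(=O)[C@H](C)CC)[C@@H]12 | target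

**Totals:** 17 steps; longest linear sequence 17 steps (1 → 27).

**Three steps most likely to fail**

1. Step 11 (methylenation/Claisen ring expansion). The enol ether 17 may not rearrange cleanly: ionisation to an ion pair with [1,3] recombination, formation of the E olefin, or a 1,5-hydrogen shift of the dienyl ether can compete, and methylenation may be incomplete. Fallback from 16, back at 18: methylenate with the Tebbe reagent at low temperature (THF/pyridine, −40 °C → rt) and isolate 17. Then promote the rearrangement at −78 °C → rt with triisobutylaluminium, which delivers hydride to the ketone as it forms and gives the C3-epimeric allylic alcohols F10. Dess–Martin oxidation of F10 returns 18.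

2. Step 10 (ring-closing metathesis to the eight-membered lactone). Initiation at the hindered allylic olefin may be slow and ring closure onto the electron-poor 1,1-disubstituted acrylate may lose out to oligomerisation. Fallback from 14, back at 16: relay metathesis. Esterify 14 (Yamaguchi conditions) with the known (2E)-2-methylocta-2,7-dienoic acid F8 to give the relay ester F9. The catalyst then loads at the unhindered terminal olefin, expels cyclopentene and is placed directly on C4, from where it closes onto the C5 vinyl group to give 16.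

3. Step 4 (cross-metathesis). The allylic, doubly oxygen-flanked terminal olefin may react too slowly with the 1,1-disubstituted acrylate, and the allylic bromide may shorten catalyst life. Fallback from 2, back at 8, building the same bromide from the aldehyde side:
   - Evans syn-aldol of the dibutylboron enolate of (R)-4-benzyl-3-[(methoxymethoxy)acetyl]oxazolidin-2-one F1 (from the oxazolidinone and (methoxymethoxy)acetic acid through the pivaloyl mixed anhydride) with 2 gives the 8,9-syn aldol adduct F2.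
   - TESOTf/2,6-lutidine gives the silyl ether F3, and LiBH4 removes the auxiliary to give the primary alcohol F4.
   - Parikh–Doering oxidation gives the aldehyde F5.
   - Morita–Baylis–Hillman reaction with methyl acrylate/DABCO gives the allylic alcohol F6 (both C7 epimers).
   - Mesylation to F7 followed by SN2' displacement with LiBr gives 8.

Further compounds
F1 | step 4 | (R)-4-benzyl-3-[(methoxymethoxy)acetyl]oxazolidin-2-one | COCOCC(=O)N1C(=O)OC[C@H]1Cc1ccccc1
F2 | step 4 | syn-aldol adduct of F1 and 2 (C8–OMOM, C9–OH) | O=C(N1C(=O)OC[C@H]1Cc1ccccc1)[C@H](OCOC)[C@@H](O)/C(C)=C/O[Si](C(C)C)(C(C)C)C(C)C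
F3 | step 4 | 9-O-triethylsilyl ether of F2 | O=C(N1C(=O)OC[C@H]1Cc1ccccc1)[C@H](OCOC)[C@@H](O[Si](CC)(CC)CC)/C(C)=C/O[Si](C(C)C)(C(C)C)C(C)C
F4 | step 4 | C7 primary alcohol | OC[C@H](OCOC)[C@@H](O[Si](CC)(CC)CC)/C(C)=C/O[Si](C(C)C)(C(C)C)C(C)C
F5 | step 4 | C7 aldehyde | O=C[C@H](OCOC)[C@@H](O[Si](CC)(CC)CC)/C(C)=C/O[Si](C(C)C)(C(C)C)C(C)C
F6 | step 4 | Morita–Baylis–Hillman adduct (C7 epimers) | COC(=O)C(=C)C(O)[C@H](OCOC)[C@@H](O[Si](CC)(CC)CC)/C(C)=C/O[Si](C(C)C)(C(C)C)C(C)C
F7 | step 4 | allylic mesylate of F6 (C7 epimers) | COC(=O)C(=C)C(OS(C)(=O)=O)[C@H](OCOC)[C@@H](O[Si](CC)(CC)CC)/C(C)=C/O[Si](C(C)C)(C(C)C)C(C)C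
F8 | step 10 | (2E)-2-methylocta-2,7-dienoic acid | C=CCCC/C=C(\C)C(=O)O
F9 | step 10 | relay ester of 14 with F8 | CC(C)(C)[Si](C)(C)OCC(=C)[C@@H]([C@@H](O[Si](C)(C)C(C)(C)C)C=C)[C@H](OCOC)[C@@H](OC(=O)/C(C)=C/CCCC=C)/C(C)=C/O[Si](C(C)C)(C(C)C)C(C)C
F10 | step 11 | C3-epimeric allylic alcohols (19 and its 3-epimer) | C=C(CO[Si](C)(C)C(C)(C)C)[C@H]1[C@@H](O[Si](C)(C)C(C)(C)C)/C=C(/C)C(O)C[C@H](O[Si](C(C)C)(C(C)C)C(C)C)/C(C)=C\[C@H]1OCOC
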